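| setting | north-east | south-west | south | birch | ash | maple | oak |
|---|---|---|---|---|---|---|---|
| starting material | 0.10 M | 0.10 M | 0.10 M | 0.10 M | 0.10 M | 0.10 M (fed, over 80 s) | 0.10 M (fed, over 80 s) |
| partner | 0.60 equiv | 0.60 equiv | 0.60 equiv | 0.600 equiv (fed, over 20 s) | 0.600 equiv (fed, over 80 s) | 0.600 equiv | 0.600 equiv |
| free catalyst | 2.5 mol% | 1.2 mol% | 1.9 mol% | 2.5 mol% | 2.5 mol% | 2.5 mol% | 2.5 mol% |
| temperature | 5 °C | 20 °C | 5 °C | 20 °C | 20 °C |  | 20 °C |
| remark | run made earlier | run made earlier | run made earlier | all else is in the flask from the start; the feed brings no volume worth counting | all else is in the flask from the start; the feed brings no volume worth counting | the addition at −20 °C, then warmed to 20 °C; the feed brings no volume worth counting | all else is in the flask from the start; the feed brings no volume worth counting |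
| time |  |  |  | 2.0 min | 2.0 min | 2.0 min | 2.0 min |

- north-east (time / min: homo dimer / %, target / %): 0.333: 1.2, 12.9; 0.833: 4.1, 29.8; 1.33: 5.5, 43.2; 2.00: 5.7, 54.6; 3.00: 7.1, 58.8; 4.00: 7.9, 59.1
- south-west (time / min: homo dimer / %, target / %): 0.417: 9.2, 21.9; 0.833: 13.1, 37.7; 1.33: 15.6, 50.7; 1.50: 15.8, 52.5; 2.00: 16.0, 57.0; 2.50: 17.4, 58.8
- south (time / min: homo dimer / %, target / %): 0.333: 2.6, 10.4; 1.00: 5.3, 26.6; 2.00: 7.9, 46.7; 3.00: 8.2, 56.9; 4.00: 9.7, 59.0; 5.00: 10.5, 59.9

(each reading ± 0.5 percentage points)

- percent here means starting material units held: one homo dimer counts as two
- steps thought possible: starting material + free catalyst -> catalyst intermediate A; partner + catalyst intermediate A <-> catalyst intermediate B; catalyst intermediate B -> free catalyst + target; 2 starting material -> homo dimer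

- which flask leads in amount of homo dimer, in percent of the starting material charged ("all alike" within 1.5 percentage points) (birch / ash / maple / oak / all alike)
- how much homo dimer is there at the end, in percent of the starting material charged: birch
- how much homo dimer is there at the end, in percent of the starting material charged: ash
- how much homo dimer is there at the end, in percent of the starting material charged: maple
- how much homo dimer is there at the end, in percent of the starting material charged: oak

- Early on, starting material stands near its charge, and that is the time to watch the homo dimer. Two starting material go at each turn, so homo dimer grows with the square of s, the fraction of starting material left.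
- If s falls along a straight line from a to b, the closed integral gives the mean of its square as (a·a + a·b + b·b) divided by 3.
- The south-west run at 0.417 min holds 9.2% homo dimer and 21.9% target, which, with up to 1.2 mol% bound to the catalyst left aside, leaves s at 68.9%. That gives 0.306 min⁻¹, the dimer pace: the fraction of the charge going to homo dimer per minute at full starting material and 20 °C. It rests on readings with a scatter of 0.5 percentage points.
- The hunch that slow feeding spares the flask meets partner as the limiting reagent, charged at 0.600 equiv. The south-west start, scaled to 2.5 mol%, makes target at 1.09 min⁻¹, while ash is fed partner at 0.450 min⁻¹, slower than that. So early in ash target can follow the feed, this reckoning takes s to fall along a straight line, and ash is the flask to watch up to 80 s.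
- Counting target alone, s ends the feed in ash at 40.0%, and this reckoning gives 21.2% homo dimer by then. Taking that homo dimer off s as well gives 16.6%, and the reckoning holds ash between the two. Oak, taken with s rising from zero to 40.0% over its feed and then held there, comes in this reckoning to 5.44%, less than ash.
- The forecast also leads with ash, giving birch 11.5%, ash 16%, maple 7.5% and oak 7%. Of ash it says: “partner starves the cycle”. Its figure for ash at the end lies below this range for the end of the feed, and its oak lies above this reckoning.

    starting material + free catalyst → catalyst intermediate A (k = 34.0 M⁻¹ s⁻¹, Ea = 47.0 kJ mol⁻¹)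
    partner + catalyst intermediate A ⇌ catalyst intermediate B (K = 250 M⁻¹, k = 41.0 M⁻¹ s⁻¹, Ea = 36.0 kJ mol⁻¹, ΔH = −59.0 kJ mol⁻¹)
    catalyst intermediate B → free catalyst + target (k = 2.20 s⁻¹, Ea = 61.0 kJ mol⁻¹)
    2 starting material → homo dimer (k = 0.0250 M⁻¹ s⁻¹, Ea = 62.0 kJ mol⁻¹)
    (constants at 20 °C)

Ash ends with 19.4% homo dimer, more than birch at 13.5%, maple at 7.86% and oak at 4.58%. Ash averages 0.0646 M of starting material over its feed, and the dimer pace with the square of that mean gives 17.0% homo dimer, while ash holds 18.3% homo dimer at 1.33 min. After the feed in oak, starting material falls from 39.8% to 33.0%, for which the dimer pace gives 2.7 points, and oak's homo dimer climbs from 2.07% to 4.58%.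

(The earlier runs and the new flask were generated by integration from invented constants.)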